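## Retrosynthetic overview
1. Ring D (the dimethylpyran) is opened first. Retro oxa-6π closure, retro 1,5-H shift and retro propargyl Claisen lead back to the 4'-O-(1,1-dimethylpropargyl) ether of 3'-methoxydaidzein.
2. The key disconnection is the ArO–C(CH3)2 bond of that ether. It gives unprotected 3'-methoxydaidzein and 3-chloro-3-methylbut-1-yne, so the bond must be made at the less acidic 4'-OH next to a free 7-OH.
3. Ring C (the pyranone) is cut at O1–C2 and C2–C3 (C2 comes from DMF) and at the aryl–acyl bond. This gives resorcinol and homovanillic acid.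
4. Ring order: rings A and B are bought, ring C is made in step 1, and ring D is made in step 3. No protecting groups are used.

Assumption: the target has no stereocentre and no free stereogenic double bond (the ring D alkene is locked cis in the ring). It is therefore achiral and there is no enantiomer to control.

## Route

**Step 1**
Reactants: 1 resorcinol; 2 homovanillic acid
Product: 4 7-hydroxy-3-(4-hydroxy-3-methoxyphenyl)-4H-chromen-4-one (3'-methoxydaidzein), via deoxybenzoin 3 (not isolated)
Conditions: BF3·OEt2 (as solvent), 85 °C, 90 min; cool to 10 °C, DMF, then MeSO2Cl (3 equiv) in DMF, 70 °C, 2 h; pour into ice water, filter, recrystallise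
Reagents that add atoms: N,N-dimethylformamide (DMF), CN(C)C=O
Why: BF3-promoted Friedel–Crafts (Nencki-type) C-acylation of resorcinol at C4 gives 3, whose activated methylene is formylated by the Vilsmeier-type DMF/MeSO2Cl reagent before the 2-OH closes ring C by addition–elimination with loss of dimethylamine; this one-pot deoxybenzoin isoflavone synthesis tolerates free phenols and forms no stereocentre.

**Step 2 (key step)**
Reactants: 4 3'-methoxydaidzein; 5 3-chloro-3-methylbut-1-yne
Product: 8 7-hydroxy-3-[3-methoxy-4-(2-methylbut-3-yn-2-yloxy)phenyl]-4H-chromen-4-one, via dipotassium bis-phenoxide 6 (not isolated), via potassium salt of the ether 7 (not isolated)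
Conditions: KOt-Bu (2.0 equiv), DMF, 0 °C, 20 min, Ar; CuI (5 mol %), then 5 (1.1 equiv, added over 1 h), 0 to 20 °C, 4 h; 1 M HCl to pH 4
Reagents that add atoms: none
Why: Proposed new method: dianion-gated, site-selective copper-catalysed propargylic etherification, in which two equivalents of KOt-Bu convert 4 into 6, whose 7-oxide is a delocalised vinylogous carboxylate (conjugate acid pKa about 7.4) while the 4'-guaiacolate (pKa about 10, a gap that widens in DMF) is the much stronger nucleophile, and CuI turns 5 through its monovalent copper acetylide and loss of chloride into an electrophilic copper allenylidene (Cu–C≡C–CMe2+ character) that the 4'-oxide captures at the tertiary carbon to make the ArO–CMe2 bond, with acetylide exchange with fresh 5 closing the cycle and slow addition at 0 °C limiting attack by the remaining 7-oxide; the closest known reaction types are copper-catalysed O-(1,1-dimethylpropargyl)ation of single phenols and dianion-controlled 4'-O-alkylation of daidzein-type isoflavones by primary halides (SN2), and their combination with a tertiary propargylic electrophile on an unprotected bis-phenol has not been shown; no stereocentre is formed.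

**Step 3**
Reactants: 8 the 4'-O-(1,1-dimethylpropargyl) ether
Product: 11 7-hydroxy-3-(8-methoxy-2,2-dimethyl-2H-chromen-6-yl)-4H-chromen-4-one (target), via ortho-allenylphenol 9 (not isolated), via ortho-quinone methide 10 (not isolated)
Conditions: PhNEt2, 190 °C, Ar, 2 h; EtOAc, cold 1 M HCl wash, chromatography
Reagents that add atoms: none
Why: The aromatic propargyl Claisen rearrangement can only go to C5' because the other ortho position carries OMe and the para position carries the isoflavone, so rearomatisation gives 9, a 1,5-hydrogen shift gives the (Z)-configured 10, and oxa-6π electrocyclisation rejoins O to CMe2 and closes ring D; the gem-dimethyl group accelerates the cascade, the free 7-OH and the chromone are inert, and no stereocentre is formed.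

## Compound list
1 | resorcinol (benzene-1,3-diol) | Oc1cccc(O)c1 | starting material
2 | homovanillic acid, (4-hydroxy-3-methoxyphenyl)acetic acid | COc1cc(CC(=O)O)ccc1O | starting material
3 | 1-(2,4-dihydroxyphenyl)-2-(4-hydroxy-3-methoxyphenyl)ethan-1-one (deoxybenzoin) | COc1cc(CC(=O)c2ccc(O)cc2O)ccc1O | intermediate (not isolated)
4 | 7-hydroxy-3-(4-hydroxy-3-methoxyphenyl)-4H-chromen-4-one (3'-methoxydaidzein) | COc1cc(-c2coc3cc(O)ccc3c2=O)ccc1O | intermediate
5 | 3-chloro-3-methylbut-1-yne | C#CC(C)(C)Cl | starting material
6 | dipotassium 7,4'-bis-phenoxide of 4 | COc1cc(-c2coc3cc([O-])ccc3c2=O)ccc1[O-].[K+].[K+] | intermediate (not isolated)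
7 | potassium 7-phenoxide of ether 8 | COc1cc(-c2coc3cc([O-])ccc3c2=O)ccc1OC(C)(C)C#C.[K+] | intermediate (not isolated)
8 | 7-hydroxy-3-[3-methoxy-4-(2-methylbut-3-yn-2-yloxy)phenyl]-4H-chromen-4-one | COc1cc(-c2coc3cc(O)ccc3c2=O)ccc1OC(C)(C)C#C | intermediate
9 | 7-hydroxy-3-[4-hydroxy-3-methoxy-5-(3-methylbuta-1,2-dien-1-yl)phenyl]-4H-chromen-4-one | COc1cc(-c2coc3cc(O)ccc3c2=O)cc(C=C=C(C)C)c1O | intermediate (not isolated)
10 | 7-hydroxy-3-[(3Z)-5-methoxy-3-(3-methylbut-2-en-1-ylidene)-4-oxocyclohexa-1,5-dien-1-yl]-4H-chromen-4-one (the vinyl arm is cis to the ring C=O) | O=C1C(OC)=CC(-c2coc3cc(O)ccc3c2=O)=C/C1=C/C=C(C)C | intermediate (not isolated)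
11 | 7-hydroxy-3-(8-methoxy-2,2-dimethyl-2H-chromen-6-yl)-4H-chromen-4-one (achiral) | COc1cc(-c2coc3cc(O)ccc3c2=O)cc2c1OC(C)(C)C=C2 | target

## Step count and risks
Total step count: 3. Longest linear sequence: 3.

**Step 2 (the proposed new step) is the most likely to fail.**
- Risk: the copper allenylidene is very reactive, so its early transition state may discriminate poorly between the two oxides. The ortho-OMe group also hinders the 4'-oxide. The 7-O-ether and the bis-ether may then form.
- Control: the desired 8 keeps the acidic 7-OH. It can be extracted into dilute Na2CO3 away from both by-products, and it shows the NaOAc UV shift typical of a free 7-OH.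
- Fallback (known chemistry): it sets out from 4 and comes back at 11. The more acidic 7-OH is capped selectively with chloromethyl methyl ether (COCCl, 1.05 equiv) and K2CO3 in acetone at 0 to 20 °C. This gives 3-(4-hydroxy-3-methoxyphenyl)-7-(methoxymethoxy)-4H-chromen-4-one F1. The only remaining phenol is alkylated with 5 under standard conditions (K2CO3, KI, CuI 10 mol %, DMF, 60 °C) to give 3-[3-methoxy-4-(2-methylbut-3-yn-2-yloxy)phenyl]-7-(methoxymethoxy)-4H-chromen-4-one F2. Heating in PhNEt2 at 190 °C gives 3-(8-methoxy-2,2-dimethyl-2H-chromen-6-yl)-7-(methoxymethoxy)-4H-chromen-4-one F3. Catalytic HCl in MeOH/THF at 50 °C then removes the acetal to give 11.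

**Step 1 is the second most likely to fail.**
- Risk: hot BF3·OEt2 may erode the guaiacol methyl ether. The triphenol 3 may also be partly O-sulfonylated or give tar in the formylation stage, which lowers yield and purity.
- Fallback: it sets out from 1 and comes back at 4, passing through 3, which is now isolated. Resorcinol 1 and commercial (4-hydroxy-3-methoxyphenyl)acetonitrile (N#CCc1ccc(O)c(OC)c1) are joined by a Houben–Hoesch reaction (ZnCl2, HCl gas, Et2O, 0 °C). This gives 1-(2,4-dihydroxyphenyl)-2-(4-hydroxy-3-methoxyphenyl)ethan-1-iminium chloride F4, which is boiled in water to give 3. Ring C is then closed separately with triethyl orthoformate (CCOC(OCC)OCC) in pyridine with catalytic piperidine at reflux to give 4.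

**Step 3 is the third most likely to fail.**
- Risk: at 190 °C the polar phenolic substrate may dissolve poorly. The product chromene may also oligomerise or darken before conversion is complete.
- Fallback: it sets out from 8 and comes back at 11 without any new compound. The pericyclic cascade is replaced by a π-acid mechanism. Ph3PAuNTf2 (3 mol %, cationic monovalent gold) in 1,2-dichloroethane/THF at 25 to 40 °C activates the alkyne for a 6-endo-dig intramolecular hydroarylation at C5'. The ArO–CMe2 bond stays intact and the C4–C4a bond forms directly at room temperature.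

## Further compounds
F1 | step 2 | 3-(4-hydroxy-3-methoxyphenyl)-7-(methoxymethoxy)-4H-chromen-4-one | COCOc1ccc2c(c1)occ(-c1ccc(O)c(OC)c1)c2=O
F2 | step 2 | 3-[3-methoxy-4-(2-methylbut-3-yn-2-yloxy)phenyl]-7-(methoxymethoxy)-4H-chromen-4-one | COCOc1ccc2c(c1)occ(-c1ccc(OC(C)(C)C#C)c(OC)c1)c2=O
F3 | step 2 | 3-(8-methoxy-2,2-dimethyl-2H-chromen-6-yl)-7-(methoxymethoxy)-4H-chromen-4-one | COCOc1ccc2c(c1)occ(-c1cc(OC)c3OC(C)(C)C=Cc3c1)c2=O
F4 | step 1 | 1-(2,4-dihydroxyphenyl)-2-(4-hydroxy-3-methoxyphenyl)ethan-1-iminium chloride | COc1cc(CC(=[NH2+])c2ccc(O)cc2O)ccc1O.[Cl-]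
F0 | step 3 | none | none
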